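The plan rests on tracing ring C back to a (Z)-aurone, so that O1–C2 is the last skeletal bond made. In one flask the exocyclic alkene is epoxidised and the spiro-epoxide is opened with acid. This enlarges the furanone to the pyranone, forms O1–C2 and ring C, and introduces the 3-oxygen. The step exploits the C5 oxygen of ring A, which steers cyclisations of this series towards aurones, and the 4'-oxygen of ring B, para to the future C2, which directs the cationic charge there. The precursor is a 4,6-bis(benzyloxy)-7-methoxy aurone carrying a 3-methoxy-4-silyloxybenzylidene group, made from a coumaranone and silylated vanillin.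

Key step: step 9

Remark: 3,5-bis(benzyloxy)phenol (1) is taken as a purchased material, and the racemic epoxide is drawn as one enantiomer.

Step 1
Reactants: 1 3,5-bis(benzyloxy)phenol
Product: 2 2,4-bis(benzyloxy)-6-hydroxybenzaldehyde
Conditions: MgCl2, Et3N, (CH2O)n, MeCN, reflux; 1 M HCl work-up
Reagents that add atoms: paraformaldehyde (as formaldehyde), C=O
Why: Magnesium-phenoxide-directed ortho-formylation (Casnati–Skattebøl reaction) places the aldehyde only next to the hydroxyl, and the two ortho positions of the symmetric phenol are equivalent, so a single salicylaldehyde should result.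

Step 2
Reactants: 2 2,4-bis(benzyloxy)-6-hydroxybenzaldehyde; 3 methyl bromoacetate
Product: 4 methyl 2-[3,5-bis(benzyloxy)-2-formylphenoxy]acetate
Conditions: K2CO3, DMF, rt
Reagents that add atoms: none
Why: Williamson O-alkylation of the only free phenol with an activated primary bromide, run at room temperature so that the electron-rich aldehyde should not close onto the ester enolate to give a benzofuran.

Step 3
Reactants: 4 methyl 2-[3,5-bis(benzyloxy)-2-formylphenoxy]acetate
Product: 5 methyl 2-[3,5-bis(benzyloxy)-2-(formyloxy)phenoxy]acetate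
Conditions: mCPBA, CH2Cl2, 0 °C to rt
Reagents that add atoms: mCPBA, O=C(OO)c1cccc(Cl)c1
Why: Baeyer–Villiger oxidation of a benzaldehyde with two ortho and one para alkoxy groups proceeds by aryl migration, so the formyl carbon is exchanged for the oxygen that becomes the 8-oxygen of the flavone.

Step 4
Reactants: 5 methyl 2-[3,5-bis(benzyloxy)-2-(formyloxy)phenoxy]acetate
Product: 7 methyl 2-[3,5-bis(benzyloxy)-2-methoxyphenoxy]acetate, via phenol intermediate 6 (not isolated)
Conditions: K2CO3, MeOH–DMF, argon, 0 °C; then MeI, rt
Reagents that add atoms: iodomethane, CI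
Why: Carbonate-mediated methanolysis of the aryl formate (transesterification) followed by Williamson O-methylation in the same flask should trap the air-sensitive phenol as it forms, and any lactone arising from the phenoxide and the neighbouring ester is reopened by methanol to the same methyl ester.

Step 5
Reactants: 7 methyl 2-[3,5-bis(benzyloxy)-2-methoxyphenoxy]acetate
Product: 8 2-[3,5-bis(benzyloxy)-2-methoxyphenoxy]acetic acid
Conditions: LiOH·H2O, THF–H2O, rt; then 1 M HCl
Reagents that add atoms: lithium hydroxide (hydroxide oxygen), [Li+].[OH-]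
Why: Ester saponification, to which the benzyl and methyl aryl ethers are inert.

Step 6
Reactants: 8 2-[3,5-bis(benzyloxy)-2-methoxyphenoxy]acetic acid
Product: 10 4,6-bis(benzyloxy)-7-methoxy-1-benzofuran-3(2H)-one, via mixed trifluoroacetic anhydride 9 (not isolated)
Conditions: (CF3CO)2O, CH2Cl2, 0 °C to rt; aq. NaHCO3 work-up
Reagents that add atoms: none
Why: Intramolecular Friedel–Crafts acylation through the acyl trifluoroacetate, which should need no Lewis acid because the attacked carbon is ortho to one benzyloxy group and para to the other, and which has only one possible site because the other position ortho to the oxyacetic chain carries the methoxy group.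

Step 7
Reactants: 11 vanillin
Product: 12 3-methoxy-4-(triisopropylsilyloxy)benzaldehyde
Conditions: TIPSCl, imidazole, DMF, rt
Reagents that add atoms: chlorotriisopropylsilane, CC(C)[Si](Cl)(C(C)C)C(C)C
Why: Imidazole-promoted O-silylation of the phenol, the triisopropylsilyl group being chosen because it should tolerate carbonate alkylations, hydrogenolysis and catalytic acid and later leaves with fluoride without harm to a prenyl ether.

Step 8
Reactants: 10 4,6-bis(benzyloxy)-7-methoxy-1-benzofuran-3(2H)-one; 12 3-methoxy-4-(triisopropylsilyloxy)benzaldehyde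
Product: 13 (Z)-4,6-bis(benzyloxy)-7-methoxy-2-[3-methoxy-4-(triisopropylsilyloxy)benzylidene]-1-benzofuran-3(2H)-one
Conditions: neutral Al2O3, CH2Cl2, rt
Reagents that add atoms: none
Why: Aldol condensation of the acidic C2 methylene of the coumaranone with the aldehyde on a neutral surface that should spare the aryl silyl ether, giving the thermodynamically preferred (Z)-alkene with the aryl group cis to O1.

Step 9
Reactants: 13 (Z)-4,6-bis(benzyloxy)-7-methoxy-2-[3-methoxy-4-(triisopropylsilyloxy)benzylidene]-1-benzofuran-3(2H)-one
Product: 15 5,7-bis(benzyloxy)-3-hydroxy-8-methoxy-2-[3-methoxy-4-(triisopropylsilyloxy)phenyl]-4H-chromen-4-one, via spiro-epoxide 14 (not isolated)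
Conditions: DMDO (acetone solution, 1.2 equiv), CH2Cl2, 0 °C to rt; then TsOH·H2O (0.2 equiv), same flask, 0 °C to rt
Reagents that add atoms: dimethyldioxirane, CC1(C)OO1
Why: Dimethyldioxirane epoxidises the exocyclic alkene between C2 and the benzylic carbon (dioxirane epoxidation of aurones) to a racemic spiro-epoxide whose two stereocentres are erased later. Acid then opens the epoxide at the benzylic carbon to a cation that the 4'-silyloxy group delocalises as a quinone-methide-like oxocarbenium; the C2 hemiketal left behind collapses to a 1,2-diketone and releases the phenolic O1, which captures the cation in a 6-exo-trig closure (its formal double bond to ring B lies outside the new ring) to make O1–C2 and ring C. Enolisation of the resulting chromane-3,4-dione gives the 3-hydroxychromone, whose 3-oxygen comes from the dioxirane. The closest known reaction type is the Auwers ring expansion of aurone dihalides to flavonols, the epoxide serving as a halogen-free equivalent that should spare the electron-rich rings A and B from nuclear halogenation. The product has no stereocentre, so no stereocontrol is required. The step needs C–O cleavage at the benzylic rather than the ketal carbon and return of O1 rather than a 1,2-acyl shift to a 3-aryl-4-hydroxycoumarin; the 4'-oxygen para to the benzylic carbon together with the C3 carbonyl, which disfavours charge at C2, should secure the first, and a protic non-chelating acid should favour the second.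

Step 10
Reactants: 15 5,7-bis(benzyloxy)-3-hydroxy-8-methoxy-2-[3-methoxy-4-(triisopropylsilyloxy)phenyl]-4H-chromen-4-one
Product: 16 5,7-bis(benzyloxy)-3,8-dimethoxy-2-[3-methoxy-4-(triisopropylsilyloxy)phenyl]-4H-chromen-4-one
Conditions: MeI, K2CO3, acetone, 40 °C
Reagents that add atoms: iodomethane, CI
Why: Williamson O-methylation of the acidic 3-hydroxyl, the only free hydroxyl in the molecule, under anhydrous carbonate conditions that a hindered aryl silyl ether should withstand.

Step 11
Reactants: 16 5,7-bis(benzyloxy)-3,8-dimethoxy-2-[3-methoxy-4-(triisopropylsilyloxy)phenyl]-4H-chromen-4-one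
Product: 17 5,7-dihydroxy-3,8-dimethoxy-2-[3-methoxy-4-(triisopropylsilyloxy)phenyl]-4H-chromen-4-one
Conditions: H2 (1 atm), Pd/C, EtOAc–THF, rt
Reagents that add atoms: none
Why: Catalytic hydrogenolysis of both benzyl aryl ethers, under which the tetrasubstituted chromone double bond, the methyl ethers and the silyl ether should remain intact.

Step 12
Reactants: 17 5,7-dihydroxy-3,8-dimethoxy-2-[3-methoxy-4-(triisopropylsilyloxy)phenyl]-4H-chromen-4-one; 18 prenyl bromide (1-bromo-3-methylbut-2-ene)
Product: 19 5-hydroxy-3,8-dimethoxy-7-[(3-methylbut-2-en-1-yl)oxy]-2-[3-methoxy-4-(triisopropylsilyloxy)phenyl]-4H-chromen-4-one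
Conditions: K2CO3 (1.2 equiv), acetone, rt
Reagents that add atoms: none
Why: Regioselective Williamson O-alkylation, in which the 7-hydroxyl (para to the carbonyl-bearing carbon, more acidic) reacts while the 5-hydroxyl is held in a hydrogen bond to the C4 carbonyl and the 4'-oxygen stays silylated.

Step 13
Reactants: 19 5-hydroxy-3,8-dimethoxy-7-[(3-methylbut-2-en-1-yl)oxy]-2-[3-methoxy-4-(triisopropylsilyloxy)phenyl]-4H-chromen-4-one
Product: 20 5-hydroxy-2-(4-hydroxy-3-methoxyphenyl)-3,8-dimethoxy-7-[(3-methylbut-2-en-1-yl)oxy]-4H-chromen-4-one (5,4'-dihydroxy-3,8,3'-trimethoxy-7-prenyloxyflavone)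
Conditions: Bu4NF, AcOH (1.1 equiv each), THF, 0 °C
Reagents that add atoms: none
Why: Fluoride-mediated cleavage of the aryl silyl ether, buffered with acetic acid, which should leave the acid-sensitive prenyl ether and the methyl ethers untouched.

Compound list
1 | 3,5-bis(benzyloxy)phenol | Oc1cc(OCc2ccccc2)cc(OCc2ccccc2)c1 | starting material
2 | 2,4-bis(benzyloxy)-6-hydroxybenzaldehyde | O=Cc1c(O)cc(OCc2ccccc2)cc1OCc1ccccc1 | intermediate
3 | methyl bromoacetate | COC(=O)CBr | starting material
4 | methyl 2-[3,5-bis(benzyloxy)-2-formylphenoxy]acetate | COC(=O)COc1cc(OCc2ccccc2)cc(OCc2ccccc2)c1C=O | intermediate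
5 | methyl 2-[3,5-bis(benzyloxy)-2-(formyloxy)phenoxy]acetate | COC(=O)COc1cc(OCc2ccccc2)cc(OCc2ccccc2)c1OC=O | intermediate
6 | methyl 2-[3,5-bis(benzyloxy)-2-hydroxyphenoxy]acetate (phenol formed in the flask, not isolated) | COC(=O)COc1cc(OCc2ccccc2)cc(OCc2ccccc2)c1O | intermediate
7 | methyl 2-[3,5-bis(benzyloxy)-2-methoxyphenoxy]acetate | COC(=O)COc1cc(OCc2ccccc2)cc(OCc2ccccc2)c1OC | intermediate
8 | 2-[3,5-bis(benzyloxy)-2-methoxyphenoxy]acetic acid | OC(=O)COc1cc(OCc2ccccc2)cc(OCc2ccccc2)c1OC | intermediate
9 | 2-[3,5-bis(benzyloxy)-2-methoxyphenoxy]acetic trifluoroacetic anhydride (formed in the flask, not isolated) | O=C(COc1cc(OCc2ccccc2)cc(OCc2ccccc2)c1OC)OC(=O)C(F)(F)F | intermediate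
10 | 4,6-bis(benzyloxy)-7-methoxy-1-benzofuran-3(2H)-one | COc1c(OCc2ccccc2)cc(OCc2ccccc2)c2C(=O)COc12 | intermediate
11 | vanillin (4-hydroxy-3-methoxybenzaldehyde) | COc1cc(C=O)ccc1O | starting material
12 | 3-methoxy-4-(triisopropylsilyloxy)benzaldehyde | COc1cc(C=O)ccc1O[Si](C(C)C)(C(C)C)C(C)C | intermediate
13 | (Z)-4,6-bis(benzyloxy)-7-methoxy-2-[3-methoxy-4-(triisopropylsilyloxy)benzylidene]-1-benzofuran-3(2H)-one | O1/C(=C\c2ccc(O[Si](C(C)C)(C(C)C)C(C)C)c(OC)c2)C(=O)c2c(OCc3ccccc3)cc(OCc3ccccc3)c(OC)c12 | intermediate
14 | (2R*,3'R*)-4,6-bis(benzyloxy)-7-methoxy-3'-[3-methoxy-4-(triisopropylsilyloxy)phenyl]-3H-spiro[1-benzofuran-2,2'-oxiran]-3-one, racemic, aryl cis to O1 (formed in the flask, not isolated) | COc1cc(ccc1O[Si](C(C)C)(C(C)C)C(C)C)[C@H]2O[C@@]23Oc4c(OC)c(OCc5ccccc5)cc(OCc5ccccc5)c4C3=O | intermediate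
15 | 5,7-bis(benzyloxy)-3-hydroxy-8-methoxy-2-[3-methoxy-4-(triisopropylsilyloxy)phenyl]-4H-chromen-4-one | COc1cc(-c2oc3c(OC)c(OCc4ccccc4)cc(OCc4ccccc4)c3c(=O)c2O)ccc1O[Si](C(C)C)(C(C)C)C(C)C | intermediate
16 | 5,7-bis(benzyloxy)-3,8-dimethoxy-2-[3-methoxy-4-(triisopropylsilyloxy)phenyl]-4H-chromen-4-one | COc1cc(-c2oc3c(OC)c(OCc4ccccc4)cc(OCc4ccccc4)c3c(=O)c2OC)ccc1O[Si](C(C)C)(C(C)C)C(C)C | intermediate
17 | 5,7-dihydroxy-3,8-dimethoxy-2-[3-methoxy-4-(triisopropylsilyloxy)phenyl]-4H-chromen-4-one | COc1cc(-c2oc3c(OC)c(O)cc(O)c3c(=O)c2OC)ccc1O[Si](C(C)C)(C(C)C)C(C)C | intermediate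
18 | prenyl bromide (1-bromo-3-methylbut-2-ene) | CC(C)=CCBr | starting material
19 | 5-hydroxy-3,8-dimethoxy-7-[(3-methylbut-2-en-1-yl)oxy]-2-[3-methoxy-4-(triisopropylsilyloxy)phenyl]-4H-chromen-4-one | COc1cc(-c2oc3c(OC)c(OCC=C(C)C)cc(O)c3c(=O)c2OC)ccc1O[Si](C(C)C)(C(C)C)C(C)C | intermediate
20 | 5-hydroxy-2-(4-hydroxy-3-methoxyphenyl)-3,8-dimethoxy-7-[(3-methylbut-2-en-1-yl)oxy]-4H-chromen-4-one | COc1cc(-c2oc3c(OC)c(OCC=C(C)C)cc(O)c3c(=O)c2OC)ccc1O | target

Total step count: 13. Longest linear sequence: 12 steps (steps 1 to 6, then 8 to 13); step 7 is a one-step side branch.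

Steps most likely to fail

Step 9. After the epoxide opens, the cation may be diverted: by a 1,2-acyl shift towards a 3-aryl-4-hydroxycoumarin skeleton, by capture of an external nucleophile, or by loss of the silyl group from the quinone-methide-like cation. If epoxidation is slow, the dioxirane may also attack the electron-rich rings. The fallback sets out from 13 and replaces the acid-driven cationic rearrangement by a base-driven substitution. The epoxide 14 would be isolated by evaporating the dioxirane solution and opened at the benzylic carbon with anhydrous HCl in Et2O at 0 °C to the chlorohydrin 4,6-bis(benzyloxy)-2-{chloro[3-methoxy-4-(triisopropylsilyloxy)phenyl]methyl}-2-hydroxy-7-methoxy-1-benzofuran-3(2H)-one F1. Treatment with Et3N in CH2Cl2 should then open the hemiketal to the diketone phenoxide, which displaces chloride in a 6-exo-tet substitution (the base-mediated Auwers endgame) and enolises, coming back to the route at 15.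

Step 6. The acid released may strip benzyl groups or shift them to carbon, and trifluoroacetylation of the activated ring may compete with the five-membered ring closure. The fallback sets out from 8 and moves the protecting groups out of the acylation. Hydrogenolysis (H2, Pd/C, EtOAc–MeOH) would give 2-(3,5-dihydroxy-2-methoxyphenoxy)acetic acid F2. The unprotected acid would be cyclised in polyphosphoric acid at 80 °C, at the same single open ortho position, to 4,6-dihydroxy-7-methoxy-1-benzofuran-3(2H)-one F3. Both hydroxyls would then be benzylated (BnBr, K2CO3, DMF), returning to the route at 10.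

Step 12. Alkylation may spill over to carbon C6 or to the chelated 5-hydroxyl, and carbonate may cleave the aryl silyl ether so that the 4'-oxygen is prenylated as well. The fallback sets out from 17 and uses a base-free Mitsunobu etherification with 3-methylbut-2-en-1-ol, PPh3 and diisopropyl azodicarboxylate in THF at 0 °C. This should engage only the acidic, non-chelated 7-hydroxyl and comes back to the route at 19; it makes no new compound (F0).

Further compounds
F1 | step 9 | 4,6-bis(benzyloxy)-2-{chloro[3-methoxy-4-(triisopropylsilyloxy)phenyl]methyl}-2-hydroxy-7-methoxy-1-benzofuran-3(2H)-one (racemic mixture of diastereomers, no configuration assigned) | COc1cc(ccc1O[Si](C(C)C)(C(C)C)C(C)C)C(Cl)C2(O)Oc3c(OC)c(OCc4ccccc4)cc(OCc4ccccc4)c3C2=O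
F2 | step 6 | 2-(3,5-dihydroxy-2-methoxyphenoxy)acetic acid | COc1c(O)cc(O)cc1OCC(=O)O
F3 | step 6 | 4,6-dihydroxy-7-methoxy-1-benzofuran-3(2H)-one | COc1c(O)cc(O)c2C(=O)COc12
F0 | step 12 | none | none
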